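The route rests on disconnecting the C1–C7 bond of the bicyclo[3.2.1]octenedione. C7 is benzylic to the 3,4-dimethoxyphenyl ring and C1 sits between the C8 and C2 carbonyls, so an acid-triggered benzylic cation at C7 is captured at C1 by the enolised dione. This one operation closes the cyclopentanone ring (C5–C8–C1–C7–C6) and sets C1 and C7. The precursor is a 6-allyl-4-methoxycyclohex-4-ene-1,3-dione that carries a 1-aryl-1-hydroxypropan-2-yl chain on its quaternary carbon. It is built from a trans-4-methyl-5-aryl butyrolactone whose carbonyl becomes C8. A final Luche reduction of C2 gives the target.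

Key step: step 9

Remark on numbering: C1–C8 are the bicyclo[3.2.1]octane locants of the target (C1 bridgehead CH, C2 carbinol, C3 methoxy carbon, C4 alkene CH, C5 allyl bridgehead, C6 methyl carbon, C7 aryl carbon, C8 ketone) and are used for the corresponding atoms of all intermediates.

Remark on the precursor: its benzylic carbon C7 is fixed as R (aryl trans to methyl on the lactone). This keeps the electron-rich ring on the lactone face opposite the C4 side chain, out of reach of the cationic C4 intermediates of step 7; the C7 configuration is erased in step 9.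

Assumption: (R)-TRIP is taken to direct the crotylboronate to the Re face of aldehyde 1; should the sense be opposite, the (S) acid is used with no other change.

Step 1
Reactants: 1 3,4-dimethoxybenzaldehyde; 2 (E)-crotylboronic acid pinacol ester
Product: 4 (1R,2R)-1-(3,4-dimethoxyphenyl)-2-methylbut-3-en-1-ol, via O-boryl homoallylic ether 3 (not isolated)
Conditions: (R)-TRIP [3,3'-bis(2,4,6-triisopropylphenyl)-1,1'-binaphthyl-2,2'-diyl hydrogen phosphate] (5 mol %), 4 Å MS, toluene, −30 °C; then aq NaHCO3
Reagents that add atoms: none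
Why: Chiral phosphoric acid-catalysed crotylboration through a closed chair transition state, in which the E boronate sets the anti relationship of C7 and C6 and the catalyst selects the aldehyde face, so both centres should arise together as 1R,2R.

Step 2
Reactants: 4 (1R,2R)-1-(3,4-dimethoxyphenyl)-2-methylbut-3-en-1-ol
Product: 6 (1R,2R)-1-(3,4-dimethoxyphenyl)-2-methylbutane-1,4-diol, via B-alkyl-9-borabicyclononane 5 (not isolated)
Conditions: 9-BBN (2.2 equiv), THF, 0 → 23 °C; then NaOH, H2O2, 0 °C
Reagents that add atoms: hydrogen peroxide, OO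
Why: Anti-Markovnikov hydroboration–oxidation, in which the bulky borane adds only to the terminal alkene carbon and neither stereocentre is touched.

Step 3
Reactants: 6 (1R,2R)-1-(3,4-dimethoxyphenyl)-2-methylbutane-1,4-diol
Product: 8 (4R,5R)-5-(3,4-dimethoxyphenyl)-4-methyloxolan-2-one, via lactol 7 (not isolated)
Conditions: TEMPO (0.2 equiv), PhI(OAc)2 (2.5 equiv), CH2Cl2, 23 °C
Reagents that add atoms: none
Why: TEMPO-mediated oxidative lactonisation, in which the oxoammonium salt oxidises the primary alcohol first, the aldehyde closes onto the benzylic hydroxyl and the lactol is oxidised again, with both centres retained (aryl trans to methyl).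

Step 4
Reactants: 8 (4R,5R)-5-(3,4-dimethoxyphenyl)-4-methyloxolan-2-one; 9 ethyl formate
Product: 10 (4R,5R)-5-(3,4-dimethoxyphenyl)-3-(hydroxymethylidene)-4-methyloxolan-2-one
Conditions: NaH (1.5 equiv), EtOH (cat.), THF, 0 → 23 °C; then cold 1 M HCl
Reagents that add atoms: none
Why: Crossed Claisen condensation (α-formylation) at the only enolisable position of the lactone, driven by formation of the stabilised enolate of the formyl lactone; this installs C4.

Step 5
Reactants: 10 (4R,5R)-5-(3,4-dimethoxyphenyl)-3-(hydroxymethylidene)-4-methyloxolan-2-one; 11 allyl methyl carbonate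
Product: 12 (3R,4R,5R)-5-(3,4-dimethoxyphenyl)-4-methyl-2-oxo-3-(prop-2-en-1-yl)oxolane-3-carbaldehyde
Conditions: Pd(PPh3)4 (5 mol %), THF, 23 °C
Reagents that add atoms: none
Why: Tsuji–Trost allylation, in which the soft formyl-lactone enolate attacks the π-allylpalladium complex at carbon (O-allyl isomers re-ionise) on the face anti to the adjacent 4-methyl group, which outweighs the more remote 5-aryl group, so the quaternary centre C5 should be set with allyl trans and formyl cis to methyl.

Step 6
Reactants: 13 methoxyacetone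
Product: 14 (Z)-1-methoxy-2-(trimethylsilyloxy)prop-1-ene
Conditions: Me3SiCl, Et3N, DMF, 100 °C; pentane extraction, distillation
Reagents that add atoms: chlorotrimethylsilane, C[Si](C)(C)Cl
Why: Silyl enol ether formation under equilibrating (House) conditions, which should place the double bond towards the methoxy-bearing carbon, with the minor terminal isomer removed by distillation.

Step 7
Reactants: 12 (3R,4R,5R)-5-(3,4-dimethoxyphenyl)-4-methyl-2-oxo-3-(prop-2-en-1-yl)oxolane-3-carbaldehyde; 14 (Z)-1-methoxy-2-(trimethylsilyloxy)prop-1-ene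
Product: 16 (3R,4R,5R)-3-(1,2-dimethoxy-3-oxobutyl)-5-(3,4-dimethoxyphenyl)-4-methyl-3-(prop-2-en-1-yl)oxolan-2-one, via dimethyl acetal 15 (not isolated)
Conditions: MeOSiMe3 (2.5 equiv), TMSOTf (0.2 equiv), CH2Cl2, −78 °C; then 14 (1.5 equiv), −78 → −40 °C; pyridine quench
Reagents that add atoms: methoxytrimethylsilane, CO[Si](C)(C)C
Why: Noyori-type acetalisation followed by Mukaiyama addition of the enol silane to the derived oxocarbenium ion forms the C4–C3 bond; the two new methoxy-bearing centres form as a mixture that step 8 erases, and the trans aryl group cannot reach the cationic carbon.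

Step 8
Reactants: 16 (3R,4R,5R)-3-(1,2-dimethoxy-3-oxobutyl)-5-(3,4-dimethoxyphenyl)-4-methyl-3-(prop-2-en-1-yl)oxolan-2-one
Product: 18 (6R)-6-[(1R,2R)-1-(3,4-dimethoxyphenyl)-1-hydroxypropan-2-yl]-4-methoxy-6-(prop-2-en-1-yl)cyclohex-4-ene-1,3-dione, via methoxy dione 17 (not isolated)
Conditions: LDA (1.2 equiv), THF, −78 → −20 °C; then LDA (2.5 equiv), −20 → 0 °C; AcOH, then pH 5 buffer
Reagents that add atoms: none
Why: Intramolecular Claisen (Dieckmann-type) acylation of the kinetic methyl-ketone enolate by the lactone carbonyl (6-exo-trig) opens the lactone and frees the C7 alkoxide; the extra base then removes the γ-proton at C3 of the dione enolate and methoxide leaves from C4 (E1cB), so the C3=C4 enol ether forms inside the ring with the required cis geometry, and no stereocentre of 18 is touched.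

Step 9
Reactants: 18 (6R)-6-[(1R,2R)-1-(3,4-dimethoxyphenyl)-1-hydroxypropan-2-yl]-4-methoxy-6-(prop-2-en-1-yl)cyclohex-4-ene-1,3-dione
Product: 19 (1R,5R,6S,7S)-7-(3,4-dimethoxyphenyl)-3-methoxy-6-methyl-5-(prop-2-en-1-yl)bicyclo[3.2.1]oct-3-ene-2,8-dione
Conditions: TfOH (10 mol %), (CF3)2CHOH–CH2Cl2 (1:4), 0 → 23 °C
Reagents that add atoms: none
Why: The acid protonates the benzylic hydroxyl, water leaves, and the 3,4-dimethoxybenzylic cation at C7 is attacked by C1 of the dione in its C1=C2 enol form; the closest known reaction type is the acid-catalysed benzylation of 1,3-dicarbonyl compounds by benzylic alcohols. The cyclopentanone ring (C5–C8–C1–C7–C6) closes in a 5-(enolexo)-exo-trig mode, which completes the bicyclo[3.2.1]octane. C1 is controlled by the quaternary C5, because the tether through C6 reaches only the ring face on which C6 stands. C7 is controlled by C6 and the forming bicycle, the aryl group settling exo, trans to the endo methyl and away from the three-carbon bridge, whichever benzylic epimer ionises. The step needs C- over O-capture: any isomer bonded through the C8 enol oxygen would be a benzylic vinylogous ester that re-ionises under the same acid and drains to the C–C bonded dione. The stabilised cation and the doubly activated C1 should make closure faster than proton loss from C6 or capture by the allyl alkene, and the ionising fluoroalcohol medium favours the free cation.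

Step 10
Reactants: 19 (1R,5R,6S,7S)-7-(3,4-dimethoxyphenyl)-3-methoxy-6-methyl-5-(prop-2-en-1-yl)bicyclo[3.2.1]oct-3-ene-2,8-dione
Product: 20 (1S,2R,5R,6S,7S)-7-(3,4-dimethoxyphenyl)-2-hydroxy-3-methoxy-6-methyl-5-(prop-2-en-1-yl)bicyclo[3.2.1]oct-3-en-8-one
Conditions: NaBH4 (1.0 equiv), CeCl3·7H2O (1.1 equiv), MeOH, −78 °C
Reagents that add atoms: none
Why: Luche 1,2-reduction, in which the cerium-activated conjugated C2 carbonyl should be reduced in preference to the non-conjugated C8 ketone (flanked by the quaternary C5 and prone to reversible hemiketal masking in methanol), with hydride arriving on the exo face, away from the endo hydrogen on C7, to give the endo 2R alcohol.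

Compound list
1 | 3,4-dimethoxybenzaldehyde | COc1ccc(C=O)cc1OC | starting material
2 | 2-[(E)-but-2-en-1-yl]-4,4,5,5-tetramethyl-1,3,2-dioxaborolane ((E)-crotylboronic acid pinacol ester) | C/C=C/CB1OC(C)(C)C(C)(C)O1 | starting material
3 | 2-{[(1R,2R)-1-(3,4-dimethoxyphenyl)-2-methylbut-3-en-1-yl]oxy}-4,4,5,5-tetramethyl-1,3,2-dioxaborolane | C=C[C@@H](C)[C@@H](OB1OC(C)(C)C(C)(C)O1)c1ccc(OC)c(OC)c1 | intermediate
4 | (1R,2R)-1-(3,4-dimethoxyphenyl)-2-methylbut-3-en-1-ol | C=C[C@@H](C)[C@@H](O)c1ccc(OC)c(OC)c1 | intermediate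
5 | 9-[(3R,4R)-4-(3,4-dimethoxyphenyl)-4-hydroxy-3-methylbutyl]-9-borabicyclo[3.3.1]nonane | C[C@H](CCB1C2CCCC1CCC2)[C@@H](O)c1ccc(OC)c(OC)c1 | intermediate
6 | (1R,2R)-1-(3,4-dimethoxyphenyl)-2-methylbutane-1,4-diol | OCC[C@@H](C)[C@@H](O)c1ccc(OC)c(OC)c1 | intermediate
7 | (4R,5R)-5-(3,4-dimethoxyphenyl)-4-methyloxolan-2-ol (both anomers) | C[C@@H]1CC(O)O[C@H]1c1ccc(OC)c(OC)c1 | intermediate
8 | (4R,5R)-5-(3,4-dimethoxyphenyl)-4-methyloxolan-2-one (aryl trans to methyl) | C[C@@H]1CC(=O)O[C@H]1c1ccc(OC)c(OC)c1 | intermediate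
9 | ethyl formate | CCOC=O | starting material
10 | (4R,5R)-5-(3,4-dimethoxyphenyl)-3-(hydroxymethylidene)-4-methyloxolan-2-one (enol form of the 3-formyl lactone) | OC=C1C(=O)O[C@@H](c2ccc(OC)c(OC)c2)[C@@H]1C | intermediate
11 | allyl methyl carbonate | C=CCOC(=O)OC | starting material
12 | (3R,4R,5R)-5-(3,4-dimethoxyphenyl)-4-methyl-2-oxo-3-(prop-2-en-1-yl)oxolane-3-carbaldehyde (allyl trans to methyl) | C=CC[C@@]1(C=O)C(=O)O[C@@H](c2ccc(OC)c(OC)c2)[C@@H]1C | intermediate
13 | methoxyacetone (1-methoxypropan-2-one) | COCC(C)=O | starting material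
14 | (Z)-1-methoxy-2-(trimethylsilyloxy)prop-1-ene | CO/C=C(/C)O[Si](C)(C)C | intermediate
15 | (3R,4R,5R)-3-(dimethoxymethyl)-5-(3,4-dimethoxyphenyl)-4-methyl-3-(prop-2-en-1-yl)oxolan-2-one | C=CC[C@@]1(C(OC)OC)C(=O)O[C@@H](c2ccc(OC)c(OC)c2)[C@@H]1C | intermediate
16 | (3R,4R,5R)-3-(1,2-dimethoxy-3-oxobutyl)-5-(3,4-dimethoxyphenyl)-4-methyl-3-(prop-2-en-1-yl)oxolan-2-one (mixture at the two side-chain carbons) | C=CC[C@@]1(C(OC)C(OC)C(C)=O)C(=O)O[C@@H](c2ccc(OC)c(OC)c2)[C@@H]1C | intermediate
17 | (6R)-6-[(1R,2R)-1-(3,4-dimethoxyphenyl)-1-hydroxypropan-2-yl]-4,5-dimethoxy-6-(prop-2-en-1-yl)cyclohexane-1,3-dione (mixture at C4 and C5 of the ring) | C=CC[C@]1(C(OC)C(OC)C(=O)CC1=O)[C@@H](C)[C@@H](O)c1ccc(OC)c(OC)c1 | intermediate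
18 | (6R)-6-[(1R,2R)-1-(3,4-dimethoxyphenyl)-1-hydroxypropan-2-yl]-4-methoxy-6-(prop-2-en-1-yl)cyclohex-4-ene-1,3-dione | C=CC[C@]1(C=C(OC)C(=O)CC1=O)[C@@H](C)[C@@H](O)c1ccc(OC)c(OC)c1 | intermediate
19 | (1R,5R,6S,7S)-7-(3,4-dimethoxyphenyl)-3-methoxy-6-methyl-5-(prop-2-en-1-yl)bicyclo[3.2.1]oct-3-ene-2,8-dione (aryl exo, methyl endo) | C=CC[C@@]12C=C(OC)C(=O)[C@@H](C1=O)[C@@H](c1ccc(OC)c(OC)c1)[C@@H]2C | intermediate
20 | (1S,2R,5R,6S,7S)-7-(3,4-dimethoxyphenyl)-2-hydroxy-3-methoxy-6-methyl-5-(prop-2-en-1-yl)bicyclo[3.2.1]oct-3-en-8-one (hydroxyl endo) | C=CC[C@@]12C=C(OC)[C@H](O)[C@@H](C1=O)[C@@H](c1ccc(OC)c(OC)c1)[C@@H]2C | target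

Total step count: 10. Longest linear sequence: 9 steps (1–5 and 7–10); step 6 prepares reagent 14.

Steps most likely to fail

Step 8. Methoxide may be lost from ketone 16 before the ring has closed, which would leave an acyclic enone of mainly the wrong geometry, or the second deprotonation may stall so that 17 survives. The fallback sets out from 12 and returns at 18, replacing steps 7 and 8. Horner–Wadsworth–Emmons olefination of 12 with dimethyl (1-methoxy-2-oxopropyl)phosphonate (LiCl, DBU, MeCN) would give the enone lactone F1 as an E/Z mixture. The E isomer, in which the quaternary carbon is cis to the acetyl group, is separated, and the Z isomer is re-equilibrated by sensitised irradiation and recycled. Treatment of F1 with LiHMDS (THF, −78 → 0 °C) then effects the same lactone-opening Claisen closure and gives 18 directly, with the alkene made before ring closure and no leaving group to expel.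

Step 9. The cation may be diverted, by proton loss from C6 or capture by the allyl alkene, or ionisation may be slowed by the water that is released. The fallback sets out from 18 and returns at 19 in two stages. Cyclodehydration of 18 (PPTS, benzene, Dean–Stark) closes the C8 enol oxygen onto C7 and should give the dihydrobenzofuranone F2, which removes both the hydroxyl group and the water. Anhydrous TMSOTf (cat.) in CH2Cl2 at −40 °C then re-ionises the benzylic C7–O bond of this vinylogous ester and C1 closes onto C7, the acid-promoted hydrobenzofuranone-to-bicyclo[3.2.1]octane shift known for this class of neolignan skeleton, to give 19.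

Step 10. Hydride may be delivered to the endo face of C2 (poor facial selectivity). The fallback sets out from 19 and returns at 20. The exo alcohol (C2 epimer) F3 from the reduction is inverted by a Mitsunobu reaction with 4-nitrobenzoic acid (PPh3, DIAD, THF) to the 4-nitrobenzoate F4. Methanolysis (K2CO3, MeOH) then releases 20.

Further compounds
F1 | step 8 | (3R,4R,5R)-5-(3,4-dimethoxyphenyl)-3-[(E)-2-methoxy-3-oxobut-1-en-1-yl]-4-methyl-3-(prop-2-en-1-yl)oxolan-2-one | C=CC[C@@]1(/C=C(/OC)C(C)=O)C(=O)O[C@@H](c2ccc(OC)c(OC)c2)[C@@H]1C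
F2 | step 9 | (2R,3R,3aR)-2-(3,4-dimethoxyphenyl)-5-methoxy-3-methyl-3a-(prop-2-en-1-yl)-3,3a-dihydro-1-benzofuran-6(2H)-one | C=CC[C@@]12C=C(OC)C(=O)C=C1O[C@@H](c1ccc(OC)c(OC)c1)[C@@H]2C
F3 | step 10 | (1S,2S,5R,6S,7S)-7-(3,4-dimethoxyphenyl)-2-hydroxy-3-methoxy-6-methyl-5-(prop-2-en-1-yl)bicyclo[3.2.1]oct-3-en-8-one | C=CC[C@@]12C=C(OC)[C@@H](O)[C@@H](C1=O)[C@@H](c1ccc(OC)c(OC)c1)[C@@H]2C
F4 | step 10 | (1S,2R,5R,6S,7S)-7-(3,4-dimethoxyphenyl)-3-methoxy-6-methyl-8-oxo-5-(prop-2-en-1-yl)bicyclo[3.2.1]oct-3-en-2-yl 4-nitrobenzoate | C=CC[C@@]12C=C(OC)[C@H](OC(=O)c3ccc(cc3)[N+](=O)[O-])[C@@H](C1=O)[C@@H](c1ccc(OC)c(OC)c1)[C@@H]2C
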